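The flavonol is disconnected across ring C at C3–C4 and O1–C8a. Ring A carries oxygen at C8a (O1), C5 and C7, which are both ortho positions and the para position relative to C4a, the carbon bearing the C4 carbonyl; fluorine at exactly these sites of a 2,4,6-trifluorobenzoyl unit is activated for SNAr. One operation therefore C-acylates the enolate of an α-benzyloxy aryl ketone (ring B, C2, C3 and two benzyl ethers already in place) and closes ring C by fluoride displacement, leaving C5–F and C7–F as masked hydroxyls. These are exchanged for 4-methoxybenzyl ethers, unmasked, and O7 is sulfated beside the chelated 5-hydroxyl before hydrogenolysis.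

Key step: step 2

Remark: compounds 1, 2 and 5 are taken as catalogue chemicals. The target is drawn as the free hydrogen sulfate, so it is liberated from its triethylammonium salt by cation exchange at the very end; such acids hydrolyse under their own acidity and are best kept cold or stored as a salt. The target has no stereocentre.

Step 1
Reactants: 1 1-(benzyloxy)-4-bromo-2-methoxybenzene; 2 2-(benzyloxy)-N-methoxy-N-methylacetamide
Product: 4 2-(benzyloxy)-1-[4-(benzyloxy)-3-methoxyphenyl]ethan-1-one, via arylmagnesium bromide 3 (not isolated)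
Conditions: 1 (1.2 eq), Mg turnings, I2 (cat.), THF, 50 °C; then 2 (1.0 eq), THF, 0 °C → rt; 1 M HCl
Reagents that add atoms: none
Why: Magnesium insertion into the aryl bromide followed by a Weinreb ketone synthesis should give the ketone cleanly, because the N-methoxy-N-methyl amide is held as a magnesium-chelated tetrahedral adduct until the acidic quench, so a second addition cannot occur and no α-halo ketone or alkoxide displacement is needed.

Step 2
Reactants: 4 2-(benzyloxy)-1-[4-(benzyloxy)-3-methoxyphenyl]ethan-1-one; 5 2,4,6-trifluorobenzoyl chloride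
Product: 8 3-(benzyloxy)-2-[4-(benzyloxy)-3-methoxyphenyl]-5,7-difluoro-4H-chromen-4-one, via lithium enolate 6 (not isolated), via trifluorophenyl 1,3-diketone 7 (not isolated)
Conditions: LiN(SiMe3)2 (2.2 eq), THF, −78 °C; then 5 (1.05 eq), −78 °C → rt; then 60 °C
Reagents that add atoms: none
Why: LiN(SiMe3)2 converts 4 into the chelated (Z)-lithium enolate 6, whose α-carbon adds to the acyl chloride and expels chloride to form C3–C4; the second equivalent of base deprotonates the more acidic diketone 7, and the enolate oxygen on the carbon bearing ring B adds to an ortho C–F carbon of the trifluorophenyl ring to give a Meisenheimer adduct that loses fluoride, forming O1–C8a. The closest known reaction type is the one-pot C-acylation of ketone enolates with ortho-fluorobenzoyl chlorides followed by intramolecular SNAr, an established entry to chromones and flavones (a fluoride-displacement counterpart of the Baker–Venkataraman diketone route). Ring C closes by a six-membered oxygen-to-aryl addition–elimination, 6-endo-trig when counted on the C4a=C8a π bond that relays the charge into the C4 carbonyl, with fluoride leaving from the ring carbon. No stereocentre is created, and the central carbon of 7 becomes planar again in the product. The step needs C- rather than O-acylation, which the tight lithium chelate in THF at −78 °C and the excess base that drains the diketone as its enolate should secure (an enol ester, if formed, is itself an acyl donor toward 6), and it needs cyclisation rather than intermolecular attack on the para fluorine, which the proximity of the enolate oxygen to the ortho C–F bond should secure. Because the two ortho fluorines of 5 are equivalent by symmetry, only one chromenone can form.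

Step 3
Reactants: 8 3-(benzyloxy)-2-[4-(benzyloxy)-3-methoxyphenyl]-5,7-difluoro-4H-chromen-4-one
Product: 10 3-(benzyloxy)-2-[4-(benzyloxy)-3-methoxyphenyl]-5,7-bis[(4-methoxybenzyl)oxy]-4H-chromen-4-one, via 5-fluoro 7-(4-methoxybenzyl) monoether 9 (not isolated)
Conditions: 4-MeOC6H4CH2OH (3 eq), KOtBu (2.6 eq), DMSO/THF, rt → 50 °C
Reagents that add atoms: 4-methoxybenzyl alcohol, COc1ccc(CO)cc1
Why: Twofold nucleophilic aromatic substitution (SNAr) should occur because C7 and C5 are para and ortho to C4a, which bears the C4 carbonyl, so both C–F bonds accept the potassium alkoxide through carbonyl-stabilised Meisenheimer adducts, and since the same group enters at both carbons no positional selectivity is required.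

Step 4
Reactants: 10 3-(benzyloxy)-2-[4-(benzyloxy)-3-methoxyphenyl]-5,7-bis[(4-methoxybenzyl)oxy]-4H-chromen-4-one
Product: 11 3-(benzyloxy)-2-[4-(benzyloxy)-3-methoxyphenyl]-5,7-dihydroxy-4H-chromen-4-one
Conditions: CF3CO2H (10 vol%), anisole (10 eq), CH2Cl2, 0 °C → rt
Reagents that add atoms: none
Why: Acidolysis of aryl 4-methoxybenzyl ethers (SN1 cleavage to the stabilised 4-methoxybenzyl cation, trapped by anisole in a Friedel–Crafts alkylation) should free both ring A hydroxyls, while the plain benzyl ethers at O3 and O4′, which ionise far more slowly, should remain.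

Step 5
Reactants: 11 3-(benzyloxy)-2-[4-(benzyloxy)-3-methoxyphenyl]-5,7-dihydroxy-4H-chromen-4-one
Product: 12 triethylammonium 3-(benzyloxy)-2-[4-(benzyloxy)-3-methoxyphenyl]-5-hydroxy-4-oxo-4H-chromen-7-yl sulfate
Conditions: SO3·NEt3 (1.5 eq), Et3N (1 eq), DMF, rt → 40 °C
Reagents that add atoms: sulfur trioxide–triethylamine complex, CC[N+](CC)(CC)S(=O)(=O)[O-]
Why: O-Sulfonation of a phenol by an amine–sulfur trioxide complex should take place only at O7, because the 7-hydroxyl is a vinylogous acid through C4=O and is deprotonated by Et3N, whereas the 5-hydroxyl is tied to the C4 carbonyl by a six-membered hydrogen bond and is the least reactive flavonoid hydroxyl toward sulfation.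

Step 6
Reactants: 12 triethylammonium 3-(benzyloxy)-2-[4-(benzyloxy)-3-methoxyphenyl]-5-hydroxy-4-oxo-4H-chromen-7-yl sulfate
Product: 14 3,5-dihydroxy-2-(4-hydroxy-3-methoxyphenyl)-4-oxo-4H-chromen-7-yl hydrogen sulfate, via triethylammonium salt 13 (not isolated)
Conditions: H2 (1 atm), 10% Pd/C, MeOH/THF, rt; filter; Dowex 50WX8 (H+ form), H2O/MeCN, 0 °C; freeze-dry
Reagents that add atoms: none
Why: Catalytic hydrogenolysis of the two benzyl ethers over palladium should leave the aryl sulfate monoester and the C2=C3 bond of the flavonol intact, and a strong-acid cation exchange resin should then swap triethylammonium for a proton to give the hydrogen sulfate.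

Compound list
1 | 1-(benzyloxy)-4-bromo-2-methoxybenzene | COc1cc(Br)ccc1OCc1ccccc1 | starting material
2 | 2-(benzyloxy)-N-methoxy-N-methylacetamide | CON(C)C(=O)COCc1ccccc1 | starting material
3 | [4-(benzyloxy)-3-methoxyphenyl]magnesium bromide | COc1cc([Mg]Br)ccc1OCc1ccccc1 | intermediate (not isolated)
4 | 2-(benzyloxy)-1-[4-(benzyloxy)-3-methoxyphenyl]ethan-1-one | COc1cc(C(=O)COCc2ccccc2)ccc1OCc1ccccc1 | intermediate
5 | 2,4,6-trifluorobenzoyl chloride | O=C(Cl)c1c(F)cc(F)cc1F | starting material
6 | lithium (Z)-2-(benzyloxy)-1-[4-(benzyloxy)-3-methoxyphenyl]ethen-1-olate | [Li]O/C(=C\OCc1ccccc1)c1ccc(OCc2ccccc2)c(OC)c1 | intermediate (not isolated)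
7 | 2-(benzyloxy)-1-[4-(benzyloxy)-3-methoxyphenyl]-3-(2,4,6-trifluorophenyl)propane-1,3-dione (racemic, present in the flask as its lithium enolate) | COc1cc(C(=O)C(OCc2ccccc2)C(=O)c2c(F)cc(F)cc2F)ccc1OCc1ccccc1 | intermediate (not isolated)
8 | 3-(benzyloxy)-2-[4-(benzyloxy)-3-methoxyphenyl]-5,7-difluoro-4H-chromen-4-one | COc1cc(-c2oc3cc(F)cc(F)c3c(=O)c2OCc2ccccc2)ccc1OCc1ccccc1 | intermediate
9 | 3-(benzyloxy)-2-[4-(benzyloxy)-3-methoxyphenyl]-5-fluoro-7-[(4-methoxybenzyl)oxy]-4H-chromen-4-one | COc1cc(-c2oc3cc(OCc4ccc(OC)cc4)cc(F)c3c(=O)c2OCc2ccccc2)ccc1OCc1ccccc1 | intermediate (not isolated)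
10 | 3-(benzyloxy)-2-[4-(benzyloxy)-3-methoxyphenyl]-5,7-bis[(4-methoxybenzyl)oxy]-4H-chromen-4-one | COc1cc(-c2oc3cc(OCc4ccc(OC)cc4)cc(OCc4ccc(OC)cc4)c3c(=O)c2OCc2ccccc2)ccc1OCc1ccccc1 | intermediate
11 | 3-(benzyloxy)-2-[4-(benzyloxy)-3-methoxyphenyl]-5,7-dihydroxy-4H-chromen-4-one | COc1cc(-c2oc3cc(O)cc(O)c3c(=O)c2OCc2ccccc2)ccc1OCc1ccccc1 | intermediate
12 | triethylammonium 3-(benzyloxy)-2-[4-(benzyloxy)-3-methoxyphenyl]-5-hydroxy-4-oxo-4H-chromen-7-yl sulfate | COc1cc(-c2oc3cc(OS(=O)(=O)[O-])cc(O)c3c(=O)c2OCc2ccccc2)ccc1OCc1ccccc1.CC[NH+](CC)CC | intermediate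
13 | triethylammonium 3,5-dihydroxy-2-(4-hydroxy-3-methoxyphenyl)-4-oxo-4H-chromen-7-yl sulfate | COc1cc(-c2oc3cc(OS(=O)(=O)[O-])cc(O)c3c(=O)c2O)ccc1O.CC[NH+](CC)CC | intermediate (not isolated)
14 | 3,5-dihydroxy-2-(4-hydroxy-3-methoxyphenyl)-4-oxo-4H-chromen-7-yl hydrogen sulfate | COc1cc(-c2oc3cc(OS(=O)(=O)O)cc(O)c3c(=O)c2O)ccc1O | target

Total step count: 6
Longest linear sequence: 6 steps (1 → 4 → 8 → 10 → 11 → 12 → 14); compounds 2 and 5 are purchased and enter directly.

Steps most likely to fail

Step 2. Competing O-acylation or double acylation of the enolate, and stalling of the ring closure at the diketone enolate, may divert material in the one-pot sequence. The fallback sets out from 4 and forms C3–C4 by an aldol addition, where only carbon attack is possible. Enolate 6 (LiN(SiMe3)2, THF, −78 °C) would be added to 2,4,6-trifluorobenzaldehyde to give 2-(benzyloxy)-1-[4-(benzyloxy)-3-methoxyphenyl]-3-hydroxy-3-(2,4,6-trifluorophenyl)propan-1-one F1 as a mixture of racemic diastereomers, all of which serve. Oxidation with Dess–Martin periodinane in CH2Cl2 should give diketone 7, now isolated. Closure with K2CO3 in DMF at 60 °C as a separate intramolecular SNAr step returns the route to 8.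

Step 3. The second displacement, at the peri C5 carbon of a ring made more electron-rich by the first ether, may lag, and long heating with excess alkoxide may open the pyranone by addition at C2. The fallback sets out from 8 and inverts the order of the two displacements. One equivalent of sodium 4-methoxybenzyl alkoxide (NaH) in toluene at 0 °C → rt should be delivered to C5 by the sodium ion bound to the C4 carbonyl, while the ring is still activated by the C7 fluorine. This should give 3-(benzyloxy)-2-[4-(benzyloxy)-3-methoxyphenyl]-7-fluoro-5-[(4-methoxybenzyl)oxy]-4H-chromen-4-one F2. The unhindered C7 fluoride, para to the carbonyl, would then be exchanged with the potassium alkoxide in DMSO at rt, which returns the route to 10.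

Step 4. Acidolysis may not stop at the 4-methoxybenzyl ethers (loss of the O3 benzyl group), and the benzylic cation may alkylate C6 or C8 of the freed ring A before it is trapped. The fallback sets out from 8 and uses ethers that are removed without acid. Allyl alcohol and NaH in THF (0 → 60 °C) should give 3-(benzyloxy)-2-[4-(benzyloxy)-3-methoxyphenyl]-5,7-bis(prop-2-en-1-yloxy)-4H-chromen-4-one F3 by the same twofold SNAr. Deallylation with catalytic Pd(PPh3)4 (zerovalent palladium) and morpholine in THF at rt, a Tsuji–Trost allyl transfer to the amine, returns the route to 11 under neutral conditions that leave benzyl ethers untouched.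

Further compounds
F1 | step 2 | 2-(benzyloxy)-1-[4-(benzyloxy)-3-methoxyphenyl]-3-hydroxy-3-(2,4,6-trifluorophenyl)propan-1-one (mixture of racemic diastereomers) | COc1cc(C(=O)C(OCc2ccccc2)C(O)c2c(F)cc(F)cc2F)ccc1OCc1ccccc1
F2 | step 3 | 3-(benzyloxy)-2-[4-(benzyloxy)-3-methoxyphenyl]-7-fluoro-5-[(4-methoxybenzyl)oxy]-4H-chromen-4-one | COc1cc(-c2oc3cc(F)cc(OCc4ccc(OC)cc4)c3c(=O)c2OCc2ccccc2)ccc1OCc1ccccc1
F3 | step 4 | 3-(benzyloxy)-2-[4-(benzyloxy)-3-methoxyphenyl]-5,7-bis(prop-2-en-1-yloxy)-4H-chromen-4-one | COc1cc(-c2oc3cc(OCC=C)cc(OCC=C)c3c(=O)c2OCc2ccccc2)ccc1OCc1ccccc1
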